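**Strategy**

Carbons are numbered from the carboxyl carbon C1 along the chain to the lactone carbonyl C19; C20 is the lactone OCH2 and the oxolane spans C6–C9. The route rests on cutting C14–C15 and C16–C17 at the exocyclic C15=C16 alkene of the dihydropyranone ring, where C14 and C17 are cis and C16 carries C20. One nickel-catalysed three-component coupling joins allylic chloride 28 (C1–C14, holding the oxolane, all four stereocentres, the (Z)-chloroalkene and the side-chain ester), propargyl silyl ether 32 and stannylpropiolate 31 by syn allyl–alkynyl addition across the alkyne, giving all twenty carbons at once. Semihydrogenation, desilylative lactonisation and ester cleavage finish.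

Key step: step 18

Remark: 2-deoxy-D-glucose 1 is drawn as the open-chain aldehyde but reacts as its cyclic hemiacetal, silyl ether 32 is taken as a purchased reagent, and locants C1–C20 on intermediates are those of the target (TBS = tert-butyldimethylsilyl).

**Route**

Step 1
Reactants: 1 2-deoxy-D-glucose
Product: 2 2-deoxy-D-arabino-hexono-1,4-lactone
Conditions: Br2, BaCO3, H2O, rt; H+ resin, concentrate
Reagents that add atoms: none
Why: Bromine-water oxidation of the cyclic hemiacetal gives the aldonic acid, which closes to the five-membered 1,4-lactone on acidic concentration; the three carbinol centres (later C7, C6 and C5) are not touched.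

Step 2
Reactants: 2 2-deoxy-D-arabino-hexono-1,4-lactone
Product: 3 3,5,6-tri-O-TBS-2-deoxy-D-arabino-hexono-1,4-lactone
Conditions: TBSCl, imidazole, DMF, rt → 45 °C
Reagents that add atoms: tert-butyldimethylsilyl chloride, CC(C)(C)[Si](C)(C)Cl
Why: Imidazole-promoted silylation protects all three hydroxyls in one operation, the weak base avoiding β-elimination of the C3 oxygen from the lactone.

Step 3
Reactants: 4 4-(trimethylsilyl)but-3-yn-1-ol
Product: 5 (4-iodobut-1-yn-1-yl)trimethylsilane
Conditions: I2, PPh3, imidazole, CH2Cl2, 0 °C → rt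
Reagents that add atoms: iodine, II
Why: Appel-type iodination converts the primary alcohol into the iodide needed for lithium–halogen exchange.

Step 4
Reactants: 5 (4-iodobut-1-yn-1-yl)trimethylsilane; 3 tri-O-TBS lactone
Product: 7 tri-O-TBS lactol carrying the 4-(trimethylsilyl)but-3-ynyl group on C9 (both anomers), via alkyllithium 6 (not isolated)
Conditions: 5, t-BuLi (2 equiv), Et2O/pentane, −78 °C; then 3, THF, −78 °C; AcOH
Reagents that add atoms: none
Why: Lithium–iodine exchange gives the primary alkyllithium, whose addition to the lactone carbonyl at −78 °C should stop at the lithium hemiketal (acyl addition of an organolithium to a lactone); the anomeric centre may stay undefined because step 5 planarises it.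

Step 5
Reactants: 7 lactol
Product: 9 (5R,6S,7R,9R)-tris-TBS 2,5-trans oxolane with the silylbutynyl chain on C9, via oxocarbenium ion 8 (not isolated)
Conditions: Et3SiH, BF3·OEt2, CH2Cl2, −78 °C
Reagents that add atoms: none
Why: Lewis-acid ionisation gives the five-membered oxocarbenium ion and the silane hydride adds to the inside face of the envelope in which the C7 silyloxy group is pseudoaxial (reductive deoxygenation of a ketose lactol), so the new C9–H should be cis to the C7 oxygen and the C9 chain trans to both the C7 oxygen and the C6 side chain, which is the (9R) centre.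

Step 6
Reactants: 9 tris-TBS oxolane
Product: 10 C4 primary alcohol (C5 and C7 still TBS ethers)
Conditions: CSA (cat.), MeOH/CH2Cl2, 0 °C
Reagents that add atoms: none
Why: Acid-catalysed methanolysis removes the unhindered primary silyl ether much faster than the two secondary ones and leaves the alkynylsilane (selective desilylation).

Step 7
Reactants: 10 C4 primary alcohol
Product: 11 C4 aldehyde
Conditions: Dess–Martin periodinane, pyridine, CH2Cl2, 0 °C → rt
Reagents that add atoms: none
Why: Dess–Martin oxidation gives the α-silyloxy aldehyde under buffered, non-epimerising conditions; it is used at once.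

Step 8
Reactants: 11 C4 aldehyde
Product: 12 3,3-dibromoalkene (C4H=C3Br2)
Conditions: CBr4, PPh3, Zn dust, CH2Cl2, rt
Reagents that add atoms: carbon tetrabromide, BrC(Br)(Br)Br
Why: Corey–Fuchs dibromo-olefination adds the carbon that becomes C3, the zinc variant avoiding acidic phosphonium bromides that could strip silyl ethers.

Step 9
Reactants: 12 dibromoalkene
Product: 14 methyl alkyne (CH3–C3≡C4), via lithium acetylide 13 (not isolated)
Conditions: n-BuLi (2.2 equiv), THF, −78 °C; MeI, −78 °C → rt
Reagents that add atoms: iodomethane, CI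
Why: Bromine–lithium exchange, Fritsch–Buttenberg–Wiechell rearrangement and deprotonation give the lithium acetylide, which iodomethane C-methylates (second stage of the Corey–Fuchs sequence); the silyl-capped alkyne is inert to n-BuLi.

Step 10
Reactants: 14 methyl alkyne
Product: 15 terminal alkyne (C13–H)
Conditions: K2CO3 (cat.), MeOH, rt
Reagents that add atoms: none
Why: Carbonate-catalysed methanolysis of the alkynyl C–Si bond frees C13–H while the silyl ethers stay.

Step 11
Reactants: 15 terminal alkyne
Product: 17 propargylic alcohol (C14–OH), via lithium acetylide 16 (not isolated)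
Conditions: n-BuLi, THF, −78 °C; (CH2O)n, −78 °C → rt; H2O
Reagents that add atoms: formaldehyde (from paraformaldehyde), C=O
Why: Deprotonation of the only terminal alkyne and addition of the acetylide to formaldehyde installs C14 as a propargylic alcohol.

Step 12
Reactants: 17 propargylic alcohol
Product: 19 (12Z)-12-chloro allylic alcohol, via cyclic alkenylalanate 18 (not isolated)
Conditions: NaAlH2(OCH2CH2OMe)2, THF, 0 °C → rt; NCS, −78 → 0 °C
Reagents that add atoms: N-chlorosuccinimide, O=C1CCC(=O)N1Cl
Why: The free hydroxyl directs trans-hydroalumination (hydride to C13, aluminium to C12 in a five-membered alanate) and N-chlorosuccinimide replaces aluminium with retention, so chlorine and C14 should end cis; the other alkyne has no free hydroxyl and is left, and the step is placed before any ester exists.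

Step 13
Reactants: 19 chloro allylic alcohol
Product: 21 (3E)-3-iodoalkene, via alkenylzirconocene 20 (not isolated)
Conditions: Cp2Zr(H)Cl (3 equiv), THF, rt → 45 °C; I2, 0 °C
Reagents that add atoms: iodine, II
Why: Syn-hydrozirconation with the Schwartz reagent puts zirconium on the less hindered, methyl-bearing C3 and hydrogen on C4, and iodinolysis with retention gives the alkenyl iodide with methyl cis to C5; one equivalent of reagent is taken up by the hydroxyl, which returns on work-up.

Step 14
Reactants: 22 2-(trimethylsilyl)ethanol; 23 bromoacetyl bromide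
Product: 24 2-(trimethylsilyl)ethyl bromoacetate
Conditions: pyridine, CH2Cl2, 0 °C
Reagents that add atoms: none
Why: Acylation of the alcohol by the acid bromide gives the bromoacetate that carries C1, C2 and the fluoride-labile ester group.

Step 15
Reactants: 21 alkenyl iodide; 24 2-(trimethylsilyl)ethyl bromoacetate
Product: 26 C1–C14 ester with free C14 hydroxyl, via Reformatsky reagent 25 (not isolated)
Conditions: 24, Zn dust, THF, rt; then 21, Pd(PPh3)4 (cat.), THF, 50 °C
Reagents that add atoms: none
Why: Zinc insertion gives the Reformatsky reagent, which should couple with the alkenyl iodide under zerovalent palladium with retention of the C3=C4 geometry (Negishi-type cross-coupling), forming C2–C3 and the β,γ-unsaturated ester; excess zinc reagent covers the free hydroxyl, and the vinylic chloride and silyl ethers are inert.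

Step 16
Reactants: 26 allylic alcohol
Product: 28 C1–C14 allylic chloride, via allylic mesylate 27 (not isolated)
Conditions: MsCl, 2,4,6-collidine, LiCl, DMF, 0 °C
Reagents that add atoms: lithium chloride, [Li+].[Cl-]
Why: Mesylation of the only free hydroxyl and SN2 displacement by chloride at the primary allylic carbon should give the chloride without allylic transposition or loss of the (12Z) geometry.

Step 17
Reactants: 29 ethyl propiolate
Product: 31 ethyl 3-(tributylstannyl)propiolate, via lithium acetylide 30 (not isolated)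
Conditions: LiN(i-Pr)2, THF, −78 °C; Bu3SnCl, −78 °C
Reagents that add atoms: tributyltin chloride, CCCC[Sn](Cl)(CCCC)CCCC
Why: Deprotonation of the acidic alkyne C–H at −78 °C and stannylation of the acetylide gives the alkynylstannane.

Step 18
Reactants: 28 C1–C14 allylic chloride; 32 tert-butyldimethyl(prop-2-yn-1-yloxy)silane; 31 ethyl 3-(tributylstannyl)propiolate
Product: 33 protected C1–C20 dienyne
Conditions: Ni(acac)2 (10 mol%), i-Bu2AlH (10 mol%), THF, 25 → 65 °C; 31 and 32 added slowly
Reagents that add atoms: none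
Why: Zerovalent nickel, made in the flask from Ni(acac)2 and i-Bu2AlH, inserts into the allylic C14–Cl bond of 28 to give an η3-allyl complex of divalent nickel; the terminal alkyne of 32 then inserts syn, the allyl group bonding through its unsubstituted terminus C14 to the unsubstituted alkyne carbon C15 with nickel ending on C16, after which the alkynyl group of 31 passes from tin to nickel and reductive elimination forms C16–C17 and returns zerovalent nickel. The closest known reaction is the nickel-catalysed three-component coupling of allyl chlorides, terminal alkynes and alkynylstannanes to 3,6-dien-1-ynes, applied here to a chlorine-bearing allyl unit and an ester-bearing stannane. No ring closes and no stereocentre is made; the only stereochemical element created is the C15=C16 geometry, fixed by the syn addition so that C14 and C17 are cis and C20 sits on C16. The step needs chemoselectivity for the allylic over the vinylic C–Cl bond (oxidative addition to the allylic chloride is far faster), regioselectivity at the allyl unit (C14 is primary, C12 fully substituted) and at the alkyne (new C–C bond to the terminal carbon, nickel next to the CH2OTBS group), and retention of the (12Z) geometry (insertion should outrun syn–anti exchange through the hindered C12). Slow addition of 31 and 32 should hold back direct allyl–alkynyl coupling and alkyne oligomerisation.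

Step 19
Reactants: 33 protected dienyne
Product: 34 (17Z)-dienoate
Conditions: H2 (1 atm), Pd/CaCO3 poisoned with Pb(OAc)2, quinoline, EtOAc, rt
Reagents that add atoms: none
Why: Syn-semihydrogenation over the lead-poisoned palladium catalyst (Lindlar reduction) should reduce only the alkyne, the most strongly adsorbed π-system, to the cis enoate and leave the vinylic chloride and the trisubstituted alkenes.

Step 20
Reactants: 34 (17Z)-dienoate
Product: 36 2-(trimethylsilyl)ethyl ester of the target, via hydroxy ester 35 (not isolated)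
Conditions: HF·pyridine, pyridine, THF, 0 °C → rt
Reagents that add atoms: none
Why: Fluoride cleaves the three silyl ethers and the freed C20 hydroxyl, held next to the ester by the cis C17=C18 alkene, should close the six-membered unsaturated lactone by acid-promoted transesterification with loss of ethanol; the 2-(trimethylsilyl)ethyl ester is stable to HF·pyridine.

Step 21
Reactants: 36 2-(trimethylsilyl)ethyl ester
Product: 37 target acid CNP0180366.1
Conditions: TASF, DMF, 0 °C → rt; dilute aq. HCl (pH 4)
Reagents that add atoms: none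
Why: Fluoride attacks silicon of the 2-(trimethylsilyl)ethyl ester, which fragments to the carboxylate, ethene and Me3SiF (fluoride-induced β-elimination) under nearly neutral conditions that should spare the lactone and the skipped diene.

**Compound list**

1 | 2-deoxy-D-glucose (2-deoxy-D-arabino-hexose) | O=CC[C@@H](O)[C@H](O)[C@H](O)CO | starting material
2 | 2-deoxy-D-arabino-hexono-1,4-lactone | OC[C@@H](O)[C@H]1OC(=O)C[C@H]1O | intermediate
3 | 3,5,6-tri-O-(tert-butyldimethylsilyl)-2-deoxy-D-arabino-hexono-1,4-lactone | CC(C)(C)[Si](C)(C)OC[C@@H](O[Si](C)(C)C(C)(C)C)[C@H]1OC(=O)C[C@H]1O[Si](C)(C)C(C)(C)C | intermediate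
4 | 4-(trimethylsilyl)but-3-yn-1-ol | C[Si](C)(C)C#CCCO | starting material
5 | (4-iodobut-1-yn-1-yl)trimethylsilane | C[Si](C)(C)C#CCCI | intermediate
6 | [4-(trimethylsilyl)but-3-yn-1-yl]lithium (not isolated) | [Li]CCC#C[Si](C)(C)C | intermediate
7 | (5R,6S,7R)-lactol: C4, C5 and C7 oxygens as TBS ethers, C9 bearing OH and the 4-(trimethylsilyl)but-3-ynyl group, both anomers | CC(C)(C)[Si](C)(C)OC[C@@H](O[Si](C)(C)C(C)(C)C)[C@H]1OC(O)(CCC#C[Si](C)(C)C)C[C@H]1O[Si](C)(C)C(C)(C)C | intermediate
8 | oxocarbenium ion (C9=O+) from 7 (not isolated) | CC(C)(C)[Si](C)(C)OC[C@@H](O[Si](C)(C)C(C)(C)C)[C@H]1[O+]=C(CCC#C[Si](C)(C)C)C[C@H]1O[Si](C)(C)C(C)(C)C | intermediate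
9 | (5R,6S,7R,9R)-oxolane: C9 chain CH2CH2C≡C–SiMe3 trans to the C6 side chain and to the C7 OTBS group; C4, C5, C7 oxygens as TBS ethers | CC(C)(C)[Si](C)(C)OC[C@@H](O[Si](C)(C)C(C)(C)C)[C@H]1O[C@H](CCC#C[Si](C)(C)C)C[C@H]1O[Si](C)(C)C(C)(C)C | intermediate
10 | (5R,6S,7R,9R)-C4 primary alcohol, C5 and C7 TBS ethers | OC[C@@H](O[Si](C)(C)C(C)(C)C)[C@H]1O[C@H](CCC#C[Si](C)(C)C)C[C@H]1O[Si](C)(C)C(C)(C)C | intermediate
11 | C4 aldehyde (same spatial arrangement; C5 becomes S by priority change) | O=C[C@@H](O[Si](C)(C)C(C)(C)C)[C@H]1O[C@H](CCC#C[Si](C)(C)C)C[C@H]1O[Si](C)(C)C(C)(C)C | intermediate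
12 | (5R,6S,7R,9R)-3,3-dibromoalkene (C4H=C3Br2) | BrC(Br)=C[C@@H](O[Si](C)(C)C(C)(C)C)[C@H]1O[C@H](CCC#C[Si](C)(C)C)C[C@H]1O[Si](C)(C)C(C)(C)C | intermediate
13 | lithium acetylide at C3 (not isolated) | [Li]C#C[C@@H](O[Si](C)(C)C(C)(C)C)[C@H]1O[C@H](CCC#C[Si](C)(C)C)C[C@H]1O[Si](C)(C)C(C)(C)C | intermediate
14 | (5R,6S,7R,9R)-methyl alkyne (CH3–C3≡C4), C13 still silylated | CC#C[C@@H](O[Si](C)(C)C(C)(C)C)[C@H]1O[C@H](CCC#C[Si](C)(C)C)C[C@H]1O[Si](C)(C)C(C)(C)C | intermediate
15 | (5R,6S,7R,9R)-diyne with terminal C12≡C13–H | CC#C[C@@H](O[Si](C)(C)C(C)(C)C)[C@H]1O[C@H](CCC#C)C[C@H]1O[Si](C)(C)C(C)(C)C | intermediate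
16 | lithium acetylide at C13 (not isolated) | CC#C[C@@H](O[Si](C)(C)C(C)(C)C)[C@H]1O[C@H](CCC#C[Li])C[C@H]1O[Si](C)(C)C(C)(C)C | intermediate
17 | (5R,6S,7R,9R)-propargylic alcohol (C12≡C13–C14H2OH) | CC#C[C@@H](O[Si](C)(C)C(C)(C)C)[C@H]1O[C@H](CCC#CCO)C[C@H]1O[Si](C)(C)C(C)(C)C | intermediate
18 | sodium cyclic alkenylalanate (Al on C12 and on the C14 oxygen; not isolated) | CC#C[C@@H](O[Si](C)(C)C(C)(C)C)[C@H]1O[C@H](CCC2=CCO[Al-]2(OCCOC)OCCOC)C[C@H]1O[Si](C)(C)C(C)(C)C.[Na+] | intermediate
19 | (5R,6S,7R,9R,12Z)-12-chloro allylic alcohol | CC#C[C@@H](O[Si](C)(C)C(C)(C)C)[C@H]1O[C@H](CC/C(Cl)=C/CO)C[C@H]1O[Si](C)(C)C(C)(C)C | intermediate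
20 | alkenylzirconocene chloride (Zr on C3, C14 oxygen also on zirconium; not isolated) | C/C(=C\[C@@H](O[Si](C)(C)C(C)(C)C)[C@H]1O[C@H](CC/C(Cl)=C/CO[Zr](Cl)(C2C=CC=C2)C2C=CC=C2)C[C@H]1O[Si](C)(C)C(C)(C)C)[Zr](Cl)(C1C=CC=C1)C1C=CC=C1 | intermediate
21 | (3E,5R,6S,7R,9R,12Z)-3-iodoalkene with free C14 hydroxyl | C/C(I)=C\[C@@H](O[Si](C)(C)C(C)(C)C)[C@H]1O[C@H](CC/C(Cl)=C/CO)C[C@H]1O[Si](C)(C)C(C)(C)C | intermediate
22 | 2-(trimethylsilyl)ethanol | C[Si](C)(C)CCO | starting material
23 | bromoacetyl bromide | BrCC(Br)=O | starting material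
24 | 2-(trimethylsilyl)ethyl bromoacetate | BrCC(=O)OCC[Si](C)(C)C | intermediate
25 | bromo{2-oxo-2-[2-(trimethylsilyl)ethoxy]ethyl}zinc (not isolated) | Br[Zn]CC(=O)OCC[Si](C)(C)C | intermediate
26 | (3E,5R,6S,7R,9R,12Z)-C1–C14 2-(trimethylsilyl)ethyl ester, C5 and C7 TBS ethers, C14–OH | C/C(=C\[C@@H](O[Si](C)(C)C(C)(C)C)[C@H]1O[C@H](CC/C(Cl)=C/CO)C[C@H]1O[Si](C)(C)C(C)(C)C)CC(=O)OCC[Si](C)(C)C | intermediate
27 | C14 mesylate of 26 (not isolated) | C/C(=C\[C@@H](O[Si](C)(C)C(C)(C)C)[C@H]1O[C@H](CC/C(Cl)=C/COS(C)(=O)=O)C[C@H]1O[Si](C)(C)C(C)(C)C)CC(=O)OCC[Si](C)(C)C | intermediate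
28 | (3E,5R,6S,7R,9R,12Z)-C1–C14 allylic chloride (C14–Cl) | C/C(=C\[C@@H](O[Si](C)(C)C(C)(C)C)[C@H]1O[C@H](CC/C(Cl)=C/CCl)C[C@H]1O[Si](C)(C)C(C)(C)C)CC(=O)OCC[Si](C)(C)C | intermediate
29 | ethyl propiolate | C#CC(=O)OCC | starting material
30 | ethyl 3-lithiopropiolate (not isolated) | [Li]C#CC(=O)OCC | intermediate
31 | ethyl 3-(tributylstannyl)propiolate | CCCC[Sn](CCCC)(CCCC)C#CC(=O)OCC | intermediate
32 | tert-butyldimethyl(prop-2-yn-1-yloxy)silane | C#CCO[Si](C)(C)C(C)(C)C | starting material
33 | (3E,5R,6S,7R,9R,12Z,15E)-protected dienyne: C14 and the C17≡C18 ynoate cis on C15=C16, CH2OTBS (C20) on C16 | C/C(=C\[C@@H](O[Si](C)(C)C(C)(C)C)[C@H]1O[C@H](CC/C(Cl)=C/C/C=C(\C#CC(=O)OCC)CO[Si](C)(C)C(C)(C)C)C[C@H]1O[Si](C)(C)C(C)(C)C)CC(=O)OCC[Si](C)(C)C | intermediate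
34 | (3E,12Z,15E,17Z)-dienoate, otherwise as 33 | C/C(=C\[C@@H](O[Si](C)(C)C(C)(C)C)[C@H]1O[C@H](CC/C(Cl)=C/C/C=C(\C=C/C(=O)OCC)CO[Si](C)(C)C(C)(C)C)C[C@H]1O[Si](C)(C)C(C)(C)C)CC(=O)OCC[Si](C)(C)C | intermediate
35 | desilylated triol hydroxy ester (C5, C7, C20 hydroxyls free; not isolated) | C/C(=C\[C@@H](O)[C@H]1O[C@H](CC/C(Cl)=C/C/C=C(\C=C/C(=O)OCC)CO)C[C@H]1O)CC(=O)OCC[Si](C)(C)C | intermediate
36 | 2-(trimethylsilyl)ethyl ester of the target (dihydropyranone closed, C5 and C7 hydroxyls free) | C/C(=C\[C@@H](O)[C@H]1O[C@H](CC/C(Cl)=C/C/C=C2\C=CC(=O)OC2)C[C@H]1O)CC(=O)OCC[Si](C)(C)C | intermediate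
37 | CNP0180366.1, (3E,5R,6S,7R,9R,12Z,15E)-acid | C/C(=C\[C@@H](O)[C@H]1O[C@H](CC/C(Cl)=C/C/C=C2\C=CC(=O)OC2)C[C@H]1O)CC(=O)O | target

**Count and risk**

Total step count: 21. Longest linear sequence: 18 steps (1, 2, 4–13, 15, 16, 18–21, from 1 to 37).

Steps most likely to fail:

1. Step 18. Direct allyl–alkynyl coupling, oligomerisation of alkyne 32, slow transfer of the electron-poor alkynyl group from tin, or syn–anti exchange in the η3-allyl complex eroding the C12=C13 geometry may defeat the coupling. The same two bonds would then be made one after the other by known reactions. Setting out from 28, copper-mediated substitution with prop-2-yn-1-ol (C#CCO; CuI, NaI, K2CO3, DMF) should give the skipped enynol F1. Hydroxyl-directed trans-hydrostannation ([Cp*RuCl]4, Bu3SnH, CH2Cl2) should place tin on C16, cis to C14, to give the alkenylstannane F2. Stille coupling with ethyl (Z)-3-iodoacrylate (CCOC(=O)/C=C\I; Pd2(dba)3, AsPh3, CuI, DMF) should give the hydroxy dienoate F3, which needs no semihydrogenation. Under the HF·pyridine conditions of step 20, F3 loses both silyl ethers and lactonises, rejoining the route at 36.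

2. Step 19. Over-reduction of the dienoate, hydrogenolysis of the vinylic C–Cl bond or cis-to-trans isomerisation on the catalyst may occur. The two hydrogens would then be delivered by hydrometalation and protonolysis. From 33, palladium-catalysed syn-hydrostannation (Pd(PPh3)4, Bu3SnH, THF, 0 °C) should give the α-stannyl dienoate F4, with tin on C18, hydrogen on C17, and C16 and the ester cis. Protodestannylation with retention takes place under acid, so F4 is taken into HF·pyridine (with p-TsOH·H2O added if the stannane persists). After desilylation and lactonisation it should emerge as 36.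

3. Step 4. The alkyllithium may enolise the lactone, with β-elimination of the C7 silanolate, or add a second time to ring-opened ketone. The chain would then be attached through an amide. From 3, aminolysis (MeNHOMe·HCl, Me3Al, CH2Cl2) should give the hydroxy Weinreb amide F5, and silylation (Et3SiCl, imidazole) the triethylsilyl ether F6. Alkyllithium 6 then adds once, through the chelated tetrahedral intermediate, to give the ketone F7. Under the conditions of step 5 (Et3SiH, BF3·OEt2) the labile triethylsilyl ether is lost, the same oxocarbenium ion 8 forms and is reduced, and the route is rejoined at 9.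

**Further compounds**

F1 | step 18 | skipped enynol: C14H2–C15≡C16–C20H2OH on the (12Z)-chloroalkene, rest as 28 | C/C(=C\[C@@H](O[Si](C)(C)C(C)(C)C)[C@H]1O[C@H](CC/C(Cl)=C/CC#CCO)C[C@H]1O[Si](C)(C)C(C)(C)C)CC(=O)OCC[Si](C)(C)C
F2 | step 18 | alkenylstannane: Bu3Sn on C16 cis to C14, C20 hydroxyl free | C/C(=C\[C@@H](O[Si](C)(C)C(C)(C)C)[C@H]1O[C@H](CC/C(Cl)=C/C/C=C(\[Sn](CCCC)(CCCC)CCCC)CO)C[C@H]1O[Si](C)(C)C(C)(C)C)CC(=O)OCC[Si](C)(C)C
F3 | step 18 | hydroxy dienoate: as 34 but with free C20 hydroxyl | C/C(=C\[C@@H](O[Si](C)(C)C(C)(C)C)[C@H]1O[C@H](CC/C(Cl)=C/C/C=C(\C=C/C(=O)OCC)CO)C[C@H]1O[Si](C)(C)C(C)(C)C)CC(=O)OCC[Si](C)(C)C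
F4 | step 19 | α-stannyl dienoate: as 34 with Bu3Sn on C18, C16 and ester cis | C/C(=C\[C@@H](O[Si](C)(C)C(C)(C)C)[C@H]1O[C@H](CC/C(Cl)=C/C/C=C(\C=C(/C(=O)OCC)[Sn](CCCC)(CCCC)CCCC)CO[Si](C)(C)C(C)(C)C)C[C@H]1O[Si](C)(C)C(C)(C)C)CC(=O)OCC[Si](C)(C)C
F5 | step 4 | hydroxy Weinreb amide from ring-opening of 3 (sugar C4 hydroxyl free) | CON(C)C(=O)C[C@@H](O[Si](C)(C)C(C)(C)C)[C@H](O)[C@H](O[Si](C)(C)C(C)(C)C)CO[Si](C)(C)C(C)(C)C
F6 | step 4 | triethylsilyl ether of F5 | CON(C)C(=O)C[C@@H](O[Si](C)(C)C(C)(C)C)[C@H](O[Si](CC)(CC)CC)[C@H](O[Si](C)(C)C(C)(C)C)CO[Si](C)(C)C(C)(C)C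
F7 | step 4 | C9 ketone bearing the 4-(trimethylsilyl)but-3-ynyl chain | C[Si](C)(C)C#CCCC(=O)C[C@@H](O[Si](C)(C)C(C)(C)C)[C@H](O[Si](CC)(CC)CC)[C@H](O[Si](C)(C)C(C)(C)C)CO[Si](C)(C)C(C)(C)C
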